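(The runs stem from a simulated flask on assumed constants; noise was put on by code.)

After 20.0 h the alpha flask, charged at 64 mM, has made 74.3 % of product, more than the 50.1 % of the zeta flask at 32 mM, and zeta is the flask asked about.

common to all: enzyme 0.01 mol%

|  | starting material | second substrate | remark | time |
|---|---|---|---|---|
| zeta | 32 mM | 1 equiv | the very flask that is asked about, followed so far |  |
| alpha | 64 mM | 1 equiv | run made earlier |  |
| flask | 32 mM | 1.00 equiv |  | 40 h |

| run | time / h | product / % | starting material / % |
|---|---|---|---|
| zeta | 1.33 | 5.3 | 95.5 |
| zeta | 4.00 | 14.1 | 85.9 |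
| zeta | 8.00 | 26.1 | 73.0 |
| zeta | 10.0 | 31.5 | 68.7 |
| zeta | 15.0 | 42.4 | 58.5 |
| zeta | 20.0 | 50.1 | 49.4 |
| alpha | 6.00 | 36.3 | 64.1 |
| alpha | 12.0 | 58.7 | 41.7 |
| alpha | 20.0 | 74.3 | 24.9 |
| alpha | 25.0 | 80.2 | 19.8 |
| alpha | 30.0 | 84.3 | 15.8 |
| alpha | 40.0 | 88.2 | 11.4 |

(standard deviation of a reading: 0.5 percentage points)

1. amount of product in percent of the starting material charged, at 4.0 h, 15 h and 40 h



We keep the books on starting material, which meets second substrate one to one, so the two together are the limiting reagent. Two entries carry the ledger: product and starting material add to 99.5 % in zeta at 20.0 h and to 99.6 % in alpha at 40.0 h. A third entry, what sits on the enzyme, is of the order of its loading, 0.01 mol% of the charge, against a scatter of 0.5 percentage points. So product is the charge less the remainder, and forecasting the course means forecasting the remainder. For 4.0 h and 15 h we take the zeta readings, 14.1 % and 42.4 %.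

For 40 h we solve at both ends and join. If the rate followed the first power of the remainder, doubling the time would square the remainder. If it followed the second power, the reciprocal of the remainder would grow in step with time. Alpha tests this: from 24.9 % at 20.0 h, twice the time gives 6.20 % at the first end and 14.2 % at the second. The reading of 11.4 % lies 0.352 of the way from the second end to the first; we call this fraction the tail place. The zeta flask, with 49.4 % left at 20.0 h, has ends of 24.4 % and 32.8 %, so the same tail place gives us 70.2 % of product at 40 h.

The forecast, holding that “the two runs should roughly overlay”, gives 14.3 %, 42.3 % and 72 %, the last higher than ours.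

The flask gives 14.3 %, 41.7 % and 69.3 %.

    product + starting complex → spent catalyst A (k = 0.710 M⁻¹ h⁻¹)
    starting material + enzyme ⇌ starting complex (K = 20.0 M⁻¹, k = 2.90 × 10⁵ M⁻¹ h⁻¹)
    ternary complex → spent catalyst B (k = 0.00930 h⁻¹)
    second substrate + starting complex ⇌ ternary complex (K = 42.0 M⁻¹, k = 3.80 × 10⁵ M⁻¹ h⁻¹)
    ternary complex → enzyme + product (k = 1300 h⁻¹)

Our figure stands 0.90 points above the flask, whose remainder puts its tail place at 0.250, lower than alpha's 0.352. Product stands short of the charge at 40 h through the falling back of starting complex to starting material and enzyme, together with the length of the run: the run without that falling back gives 96.3 % instead of 69.3 %, and the run ten times as long gives 96.1 %, while the run without the turning of ternary complex into spent catalyst B gives 70.2 %. Over ten times the time, the 30.7 % left at 40 h has a second end of 4.23 %, and the flask holds 3.89 % at 400 h, a tail place of 0.0816.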